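The route rests on disconnecting the O1–C2 bond of ring C together with the C3–O bond, the latter traced back to a C3–I bond. The key step exploits the fact that C3, lying between C2 (which bears ring B) and the C4 carbonyl, is the carbon that receives the electrophile when an aryl alkynyl ketone is closed by a ring-A oxygen. One operation therefore forms O1–C2, closes ring C and places iodine at C3. The precursor is an ynone joining ring A (ketone side) to ring B (alkyne terminus), in which the future O1 is a methyl ether and the future C5 oxygen is a free phenol hydrogen-bonded to the ketone, which steers the closure.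

Key step: step 4

Remark: the oxygen that becomes O1 is carried as its methyl ether and the oxygen that becomes the C5 substituent as the free phenol, because a phenol ortho to the ketone hydrogen-bonds to the carbonyl oxygen and so turns the alkyne toward the other ortho oxygen; the C5 hydroxyl is methylated after the cyclisation.

Step 1
Reactants: 1 3,4,5-trimethoxyphenol
Product: 3 6-hydroxy-2,3,4-trimethoxybenzaldehyde, via 2-(hydroxymethyl)-3,4,5-trimethoxyphenol 2 (not isolated)
Conditions: MgCl2 (2 equiv), Et3N (2 equiv), paraformaldehyde (3 equiv), THF, reflux; then 1 M HCl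
Reagents that add atoms: formaldehyde (from paraformaldehyde), C=O
Why: Magnesium-mediated ortho-formylation (Casnati–Skattebøl reaction): the ArOMgCl phenoxide delivers formaldehyde to the carbon next to the phenol oxygen to give benzylic alcohol 2, a second formaldehyde oxidises it by hydride transfer, and since C2 and C6 of 1 are equivalent and C4 is blocked only one aldehyde can form.

Step 2
Reactants: 3 6-hydroxy-2,3,4-trimethoxybenzaldehyde; 4 2-ethynylanisole
Product: 6 2-[1-hydroxy-3-(2-methoxyphenyl)prop-2-yn-1-yl]-3,4,5-trimethoxyphenol (racemic), via lithium (2-methoxyphenyl)acetylide 5 (not isolated)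
Conditions: 4 (2.4 equiv), n-BuLi (2.3 equiv), THF, −78 °C; then 3 in THF, −78 °C to 0 °C; sat. aq. NH4Cl; crude product used directly
Reagents that add atoms: none
Why: 1,2-Addition of a lithium acetylide to an aldehyde: the first equivalent of 5 only deprotonates the phenol and the second adds to the formyl group, the carbinol centre being formed as a racemate that is erased in step 3.

Step 3
Reactants: 6 2-[1-hydroxy-3-(2-methoxyphenyl)prop-2-yn-1-yl]-3,4,5-trimethoxyphenol (racemic)
Product: 7 1-(6-hydroxy-2,3,4-trimethoxyphenyl)-3-(2-methoxyphenyl)prop-2-yn-1-one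
Conditions: activated MnO2 (15 equiv), CH2Cl2, rt; filtration through Celite
Reagents that add atoms: none
Why: Selective MnO2 oxidation of a benzylic and propargylic alcohol: the doubly activated secondary carbinol should be oxidised under neutral heterogeneous conditions that leave the phenol, the alkyne and the aryl ethers untouched and do not trigger cyclisation of the hydroxy ynone.

Step 4
Reactants: 7 1-(6-hydroxy-2,3,4-trimethoxyphenyl)-3-(2-methoxyphenyl)prop-2-yn-1-one
Product: 9 5-hydroxy-3-iodo-7,8-dimethoxy-2-(2-methoxyphenyl)-4H-chromen-4-one, via O1-methyloxonium chloride 8 (not isolated)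
Conditions: ICl (1.05 equiv, 1.0 M in CH2Cl2, slow addition), CH2Cl2, −78 °C; aq. Na2S2O3 added cold
Reagents that add atoms: iodine monochloride, ClI
Why: ICl adds its iodine to the alkyne carbon next to the ketone while the C2' methoxy oxygen of ring A attacks, anti and in the plane, the alkyne carbon that carries ring B, and chloride then takes the methyl group off oxonium 8 as chloromethane, so that the O1–C2 and C3–I bonds form together. The closest known reaction type is the ICl-induced demethylative iodocyclisation of 2-methoxyaryl alkynyl ketones to 3-iodochromones, applied here to a substrate with one additional free phenol. Ring C closes in the 6-endo-dig mode and no stereocentre is created. The choice between the two ring-A oxygens that flank the ketone is secured by the hydrogen bond from the C6' hydroxyl to the carbonyl oxygen, which fixes the carbonyl on the phenol side, places the alkyne against the C2' methoxy oxygen and is carried unbroken into the 5-OH to C4=O chelate of 9, whereas attack by the phenol oxygen would first require this bond to be broken. The 6-endo mode is favoured over 5-exo closure and over 5-endo attack of the ring-B methoxy group, both of which would hit the carbon next to the ketone, because positive charge develops only at the carbon stabilised by the 2-methoxyphenyl group. Iodination of the electron-rich C5' position of ring A is held back by slow addition of about one equivalent of ICl at −78 °C and a cold thiosulfate quench, since capture of the activated alkyne is intramolecular and preorganised.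

Step 5
Reactants: 9 5-hydroxy-3-iodo-7,8-dimethoxy-2-(2-methoxyphenyl)-4H-chromen-4-one
Product: 10 3-iodo-5,7,8-trimethoxy-2-(2-methoxyphenyl)-4H-chromen-4-one
Conditions: MeI (5 equiv), K2CO3 (3 equiv), DMF, 45 °C
Reagents that add atoms: iodomethane, CI
Why: Williamson O-methylation of the chelated 5-hydroxyl: carbonate in warm DMF should be enough to break the hydrogen bond to the C4 carbonyl, and the alkenyl iodide at C3 does not react with K2CO3 or MeI.

Step 6
Reactants: 10 3-iodo-5,7,8-trimethoxy-2-(2-methoxyphenyl)-4H-chromen-4-one
Product: 11 3,5,7,8-tetramethoxy-2-(2-methoxyphenyl)-4H-chromen-4-one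
Conditions: CuI (10 mol %), 1,10-phenanthroline (20 mol %), Cs2CO3 (2 equiv), MeOH, 110 °C, sealed tube
Reagents that add atoms: methanol, CO
Why: Ullmann-type copper-catalysed C–O coupling of an sp2 iodide with an alcohol: the phenanthroline-bound methoxide of monovalent copper should insert into the C3–I bond, which the adjacent C4 carbonyl activates, and reductive elimination gives the C3 methyl ether while the aryl group on C2 hinders conjugate attack of methoxide.

Compound list
1 | 3,4,5-trimethoxyphenol | COc1cc(O)cc(OC)c1OC | starting material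
2 | 2-(hydroxymethyl)-3,4,5-trimethoxyphenol (bound to magnesium in the flask, not isolated) | OCc1c(O)cc(OC)c(OC)c1OC | intermediate
3 | 6-hydroxy-2,3,4-trimethoxybenzaldehyde | O=Cc1c(O)cc(OC)c(OC)c1OC | intermediate
4 | 2-ethynylanisole (1-ethynyl-2-methoxybenzene) | COc1ccccc1C#C | starting material
5 | lithium (2-methoxyphenyl)acetylide, LiC≡C–C6H4-2-OMe (formed in the flask, not isolated) | COc1ccccc1C#[C-].[Li+] | intermediate
6 | 2-[1-hydroxy-3-(2-methoxyphenyl)prop-2-yn-1-yl]-3,4,5-trimethoxyphenol (racemic) | COc1ccccc1C#CC(O)c1c(O)cc(OC)c(OC)c1OC | intermediate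
7 | 1-(6-hydroxy-2,3,4-trimethoxyphenyl)-3-(2-methoxyphenyl)prop-2-yn-1-one | COc1ccccc1C#CC(=O)c1c(O)cc(OC)c(OC)c1OC | intermediate
8 | 5-hydroxy-3-iodo-7,8-dimethoxy-2-(2-methoxyphenyl)-1-methyl-4-oxo-4H-chromen-1-ium chloride (not isolated) | COc1ccccc1C1=C(I)C(=O)c2c(O)cc(OC)c(OC)c2[O+]1C.[Cl-] | intermediate
9 | 5-hydroxy-3-iodo-7,8-dimethoxy-2-(2-methoxyphenyl)-4H-chromen-4-one | COc1ccccc1-c1oc2c(OC)c(OC)cc(O)c2c(=O)c1I | intermediate
10 | 3-iodo-5,7,8-trimethoxy-2-(2-methoxyphenyl)-4H-chromen-4-one | COc1ccccc1-c1oc2c(OC)c(OC)cc(OC)c2c(=O)c1I | intermediate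
11 | 3,5,7,8-tetramethoxy-2-(2-methoxyphenyl)-4H-chromen-4-one | COc1ccccc1-c1oc2c(OC)c(OC)cc(OC)c2c(=O)c1OC | target

Total step count: 6
Longest linear sequence: 6 steps (1 to 11; 4 enters in step 2)

Steps most likely to fail

Step 4. What may go wrong is closure of ring C through the phenol oxygen instead of the methoxy oxygen, or iodination of ring A before the alkyne is captured. The fallback replaces the hydrogen-bond control by a blocking group. Setting out from 3, TsCl/Et3N/DMAP in CH2Cl2 should give 2-formyl-3,4,5-trimethoxyphenyl 4-methylbenzenesulfonate F1. Addition of 5 (1.2 equiv, THF, −78 °C) should give racemic 2-[1-hydroxy-3-(2-methoxyphenyl)prop-2-yn-1-yl]-3,4,5-trimethoxyphenyl 4-methylbenzenesulfonate F2, and MnO2 in CH2Cl2 should give the ynone 3,4,5-trimethoxy-2-[3-(2-methoxyphenyl)prop-2-ynoyl]phenyl 4-methylbenzenesulfonate F3. In this ynone the sulfonylated oxygen is not nucleophilic and ring A is deactivated, so ICl (CH2Cl2, −78 °C to rt) can close ring C only through the C2' methoxy oxygen. This is the standard substrate class for the cyclisation and should give 3-iodo-7,8-dimethoxy-2-(2-methoxyphenyl)-4-oxo-4H-chromen-5-yl 4-methylbenzenesulfonate F4. K2CO3 in MeOH/H2O at 50 °C should then cleave the sulfonate and bring the route back at 9.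

Step 6. What may go wrong is loss of iodine by reduction, or conjugate attack of methoxide at C2 with opening of ring C in hot basic methanol. The fallback introduces the oxygen through boron at low temperature. Setting out from 10, iodine–magnesium exchange with i-PrMgCl·LiCl (THF, −40 °C), trapping with B(OMe)3 and oxidation in the same flask with NaBO3·4H2O should give the flavonol 3-hydroxy-5,7,8-trimethoxy-2-(2-methoxyphenyl)-4H-chromen-4-one F5. MeI/K2CO3 in acetone at reflux should then methylate the 3-hydroxyl and bring the route back at 11.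

Step 2. What may go wrong is stalling of the addition, because the lithium phenoxide formed first deactivates the aldehyde and may precipitate. The fallback masks the phenol before the C–C bond is made. Setting out from 3, MOMCl/i-Pr2NEt in CH2Cl2 should give 2,3,4-trimethoxy-6-(methoxymethoxy)benzaldehyde F6. Acetylide 5 (1.2 equiv, THF, −78 °C) should add to give racemic 3-(2-methoxyphenyl)-1-[2,3,4-trimethoxy-6-(methoxymethoxy)phenyl]prop-2-yn-1-ol F7, and MnO2 should give 3-(2-methoxyphenyl)-1-[2,3,4-trimethoxy-6-(methoxymethoxy)phenyl]prop-2-yn-1-one F8. Then 2 M HCl in THF at rt should remove the acetal ortho to the ketone and bring the route back at 7, so that the hydrogen bond needed in step 4 is restored before the cyclisation.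

Further compounds
F1 | step 4 | 2-formyl-3,4,5-trimethoxyphenyl 4-methylbenzenesulfonate | O=Cc1c(OS(=O)(=O)c2ccc(C)cc2)cc(OC)c(OC)c1OC
F2 | step 4 | 2-[1-hydroxy-3-(2-methoxyphenyl)prop-2-yn-1-yl]-3,4,5-trimethoxyphenyl 4-methylbenzenesulfonate (racemic) | COc1ccccc1C#CC(O)c1c(OS(=O)(=O)c2ccc(C)cc2)cc(OC)c(OC)c1OC
F3 | step 4 | 3,4,5-trimethoxy-2-[3-(2-methoxyphenyl)prop-2-ynoyl]phenyl 4-methylbenzenesulfonate | COc1ccccc1C#CC(=O)c1c(OS(=O)(=O)c2ccc(C)cc2)cc(OC)c(OC)c1OC
F4 | step 4 | 3-iodo-7,8-dimethoxy-2-(2-methoxyphenyl)-4-oxo-4H-chromen-5-yl 4-methylbenzenesulfonate | COc1ccccc1-c1oc2c(OC)c(OC)cc(OS(=O)(=O)c3ccc(C)cc3)c2c(=O)c1I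
F5 | step 6 | 3-hydroxy-5,7,8-trimethoxy-2-(2-methoxyphenyl)-4H-chromen-4-one | COc1ccccc1-c1oc2c(OC)c(OC)cc(OC)c2c(=O)c1O
F6 | step 2 | 2,3,4-trimethoxy-6-(methoxymethoxy)benzaldehyde | COCOc1cc(OC)c(OC)c(OC)c1C=O
F7 | step 2 | 3-(2-methoxyphenyl)-1-[2,3,4-trimethoxy-6-(methoxymethoxy)phenyl]prop-2-yn-1-ol (racemic) | COCOc1cc(OC)c(OC)c(OC)c1C(O)C#Cc1ccccc1OC
F8 | step 2 | 3-(2-methoxyphenyl)-1-[2,3,4-trimethoxy-6-(methoxymethoxy)phenyl]prop-2-yn-1-one | COCOc1cc(OC)c(OC)c(OC)c1C(=O)C#Cc1ccccc1OC
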